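**Retrosynthetic overview**

1. The phenol and carbinol protecting groups come off last by methanolysis; just before that, the chalcone is made by aldol condensation on the C8 acetyl group, after all reductions are finished.
2. The side-chain carbinol comes from CBS reduction of a styryl ketone followed by hydrogenation of the alkene.
3. The only ring to be formed, the pyran ring of the chroman, is closed by an intramolecular Friedel–Crafts-type Michael addition of the phloroglucinol ring carbon onto a tethered dienone; the C2 aryl ether centre directs C4 (2,4-trans).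
4. The cyclization substrate comes from cross-metathesis of a homoallylic aryl ether (fragments A + B, joined by Mitsunobu inversion) with an aryl divinyl ketone (fragment C).
5. Fragment A is made from 2',4',6'-trihydroxyacetophenone, B from 4-hydroxybenzaldehyde (Brown allylation), C from 4-hydroxybenzylideneacetone (Mannich/elimination).

Assumption: the target is taken as drawn, which by CIP analysis is (2R,4S) in the chroman (2,4-trans) with an R side-chain carbinol.

**Route**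

Step 1
Reactants: 1 1-(2,4,6-trihydroxyphenyl)ethan-1-one
Product: 2 1-[4-(tert-butyldimethylsilyloxy)-2,6-dihydroxyphenyl]ethan-1-one
Conditions: TBSCl (1.05 equiv), imidazole, DMF, 0 °C
Reagents that add atoms: tert-butyldimethylsilyl chloride CC(C)(C)[Si](C)(C)Cl
Why: Silyl ether formation goes to the para hydroxyl, the only one that is neither hydrogen-bonded to the acetyl carbonyl nor flanked by it.

Step 2
Reactants: 2 1-[4-(tert-butyldimethylsilyloxy)-2,6-dihydroxyphenyl]ethan-1-one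
Product: 3 1-[4-(tert-butyldimethylsilyloxy)-2-hydroxy-6-methoxyphenyl]ethan-1-one
Conditions: MeOH (1.1 equiv), PPh3, DIAD, THF, 0 °C → rt
Reagents that add atoms: methanol CO
Why: Mitsunobu O-methylation is neutral (the aryl silyl ether survives) and stops after one methyl group because the remaining ortho hydroxyl is locked in a strong hydrogen bond to the ketone.

Step 3
Reactants: 4 4-hydroxybenzaldehyde
Product: 5 4-formylphenyl pivalate
Conditions: PivCl, Et3N, DMAP (cat.), CH2Cl2, 0 °C → rt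
Reagents that add atoms: pivaloyl chloride CC(C)(C)C(=O)Cl
Why: DMAP-catalysed O-acylation gives an electron-withdrawing phenol protecting group, chosen so that the benzylic centre made next cannot ionize in steps 5 and 10.

Step 4
Reactants: 5 4-formylphenyl pivalate
Product: 6 4-[(1S)-1-hydroxybut-3-en-1-yl]phenyl pivalate
Conditions: (−)-Ipc2B(allyl) (1 M in pentane, 1.3 equiv), Et2O, −78 °C; then HOCH2CH2NH2, rt
Reagents that add atoms: (−)-B-allyldiisopinocampheylborane C=CCB([C@@H]1C[C@@H]2C[C@H]([C@H]1C)C2(C)C)[C@@H]1C[C@@H]2C[C@H]([C@H]1C)C2(C)C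
Why: Brown asymmetric allylboration through a chair Zimmerman–Traxler transition state, in which the reagent derived from (+)-α-pinene attacks the Si face of aryl aldehydes and so sets the S carbinol (as it does with benzaldehyde).

Step 5
Reactants: 3 1-[4-(tert-butyldimethylsilyloxy)-2-hydroxy-6-methoxyphenyl]ethan-1-one; 6 4-[(1S)-1-hydroxybut-3-en-1-yl]phenyl pivalate
Product: 7 4-[(1R)-1-[2-acetyl-5-(tert-butyldimethylsilyloxy)-3-methoxyphenoxy]but-3-en-1-yl]phenyl pivalate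
Conditions: PPh3, DIAD, toluene, 0 °C → rt
Reagents that add atoms: none
Why: Mitsunobu etherification, in which SN2 attack of the phenol on the alkoxyphosphonium ion inverts the carbinol centre (S to R) while the acyloxy-deactivated aryl ring suppresses the ionization that would erode the ee.

Step 6
Reactants: 8 (E)-4-(4-hydroxyphenyl)but-3-en-2-one
Product: 9 4-[(E)-3-oxobut-1-en-1-yl]phenyl pivalate
Conditions: PivCl, Et3N, DMAP (cat.), CH2Cl2, 0 °C → rt
Reagents that add atoms: pivaloyl chloride CC(C)(C)C(=O)Cl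
Why: Simple DMAP-catalysed O-acylation of the phenol; the enone is untouched.

Step 7
Reactants: 9 4-[(E)-3-oxobut-1-en-1-yl]phenyl pivalate
Product: 10 4-[(E)-5-(dimethylamino)-3-oxopent-1-en-1-yl]phenyl pivalate
Conditions: LiN(SiMe3)2 (1.05 equiv), THF, −78 °C; CH2=NMe2+ I− (Eschenmoser's salt), −78 °C → rt
Reagents that add atoms: N,N-dimethylmethyleneiminium iodide C=[N+](C)C.[I-]
Why: Mannich reaction, in which the methyl group is the only enolizable position and its lithium enolate is aminomethylated by the iminium salt.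

Step 8
Reactants: 10 4-[(E)-5-(dimethylamino)-3-oxopent-1-en-1-yl]phenyl pivalate
Product: 12 4-[(E)-3-oxopenta-1,4-dien-1-yl]phenyl pivalate, via trimethylammonium iodide 11 (not isolated)
Conditions: MeI (5 equiv), CH2Cl2, rt; then aq. NaHCO3, rt (used at once, trace BHT)
Reagents that add atoms: none
Why: Exhaustive N-methylation followed by E1cB (Hofmann-type) elimination of trimethylamine from the β-ammonio ketone gives the vinyl ketone.

Step 9
Reactants: 7 4-[(1R)-1-[2-acetyl-5-(tert-butyldimethylsilyloxy)-3-methoxyphenoxy]but-3-en-1-yl]phenyl pivalate; 12 4-[(E)-3-oxopenta-1,4-dien-1-yl]phenyl pivalate (2.5 equiv)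
Product: 13 4-[(1R,3E,6E)-1-[2-acetyl-5-(tert-butyldimethylsilyloxy)-3-methoxyphenoxy]-5-oxo-7-[4-(pivaloyloxy)phenyl]hepta-3,6-dien-1-yl]phenyl pivalate
Conditions: second-generation Hoveyda–Grubbs catalyst RuCl2(H2IMes)(=CH-C6H4-2-OiPr) (5 mol %), CH2Cl2, 40 °C
Reagents that add atoms: none
Why: Olefin cross-metathesis between the terminal alkene and the electron-poor vinyl ketone is selective for the cross product and gives the E enone, while the styryl double bond is too hindered and deactivated to take part.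

Step 10
Reactants: 13 4-[(1R,3E,6E)-1-[2-acetyl-5-(tert-butyldimethylsilyloxy)-3-methoxyphenoxy]-5-oxo-7-[4-(pivaloyloxy)phenyl]hepta-3,6-dien-1-yl]phenyl pivalate
Product: 14 4-[(2R,4R)-8-acetyl-5-(tert-butyldimethylsilyloxy)-7-methoxy-4-[(E)-2-oxo-4-[4-(pivaloyloxy)phenyl]but-3-en-1-yl]-3,4-dihydro-2H-chromen-2-yl]phenyl pivalate (2,4-trans)
Conditions: Sc(OTf)3 (10–20 mol %), MeCN–CH2Cl2, 0.02 M, 0 °C → rt
Reagents that add atoms: none
Why: Intramolecular Friedel–Crafts-type Michael addition, in which the ring carbon ortho to the ether oxygen (the only one that can close a six-membered ring) attacks the Lewis-acid-activated enone through a chair-like transition state with the C2 aryl pseudo-equatorial and the enone arm pseudo-axial to avoid A(1,3) strain with the peri silyloxy group, giving the 2,4-trans chroman (same spatial arrangement as 4S in the target; the descriptor reads 4R only because the ketone arm outranks C3).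

Step 11
Reactants: 14 4-[(2R,4R)-8-acetyl-5-(tert-butyldimethylsilyloxy)-7-methoxy-4-[(E)-2-oxo-4-[4-(pivaloyloxy)phenyl]but-3-en-1-yl]-3,4-dihydro-2H-chromen-2-yl]phenyl pivalate
Product: 15 4-[(2R,4S)-8-acetyl-5-(tert-butyldimethylsilyloxy)-4-[(2S,3E)-2-hydroxy-4-[4-(pivaloyloxy)phenyl]but-3-en-1-yl]-7-methoxy-3,4-dihydro-2H-chromen-2-yl]phenyl pivalate
Conditions: (R)-2-methyl-CBS-oxazaborolidine (0.5 equiv), catecholborane (2 equiv), toluene, −78 °C; MeOH quench
Reagents that add atoms: none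
Why: Corey–Bakshi–Shibata reduction, in which the (R)-catalyst delivers hydride to the enone with the styryl group as the large substituent to give the S allylic alcohol (the R carbinol of the target once the alkene is saturated), while the di-ortho-substituted aryl methyl ketone is too hindered to react at −78 °C.

Step 12
Reactants: 15 4-[(2R,4S)-8-acetyl-5-(tert-butyldimethylsilyloxy)-4-[(2S,3E)-2-hydroxy-4-[4-(pivaloyloxy)phenyl]but-3-en-1-yl]-7-methoxy-3,4-dihydro-2H-chromen-2-yl]phenyl pivalate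
Product: 17 4-[(2R,4S)-4-[(2R)-2-acetoxy-4-[4-(pivaloyloxy)phenyl]butyl]-8-acetyl-5-(tert-butyldimethylsilyloxy)-7-methoxy-3,4-dihydro-2H-chromen-2-yl]phenyl pivalate, via saturated alcohol 16 (not isolated)
Conditions: H2 (3 atm), RhCl(PPh3)3 (10 mol %), THF, rt; then Ac2O, pyridine, DMAP, rt
Reagents that add atoms: acetic anhydride CC(=O)OC(C)=O
Why: Homogeneous hydrogenation with Wilkinson's catalyst saturates only the disubstituted alkene without hydrogenolysis of the allylic or benzylic C–O bonds, and DMAP-catalysed acetylation then masks the carbinol; no stereocentre is touched (S becomes R only through the priority change).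

Step 13
Reactants: 17 4-[(2R,4S)-4-[(2R)-2-acetoxy-4-[4-(pivaloyloxy)phenyl]butyl]-8-acetyl-5-(tert-butyldimethylsilyloxy)-7-methoxy-3,4-dihydro-2H-chromen-2-yl]phenyl pivalate; 5 4-formylphenyl pivalate (1.3 equiv)
Product: 20 4-[(E)-3-[(2R,4S)-4-[(2R)-2-acetoxy-4-[4-(pivaloyloxy)phenyl]butyl]-5-(tert-butyldimethylsilyloxy)-7-methoxy-2-[4-(pivaloyloxy)phenyl]-3,4-dihydro-2H-chromen-8-yl]-3-oxoprop-1-en-1-yl]phenyl pivalate, via lithium aldolate 18 (not isolated), via β-mesyloxy ketone 19 (not isolated)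
Conditions: LiN(SiMe3)2 (1.1 equiv), THF, −78 °C; 5; MsCl (1.5 equiv), −78 → 0 °C; DBU (3 equiv), 0 °C → rt
Reagents that add atoms: none
Why: Directed crossed aldol condensation, in which LiN(SiMe3)2 deprotonates the methyl ketone in preference to the esters, the enolate adds to the aldehyde, and mesylation with E1cB elimination gives the E chalcone.

Step 14
Reactants: 20 4-[(E)-3-[(2R,4S)-4-[(2R)-2-acetoxy-4-[4-(pivaloyloxy)phenyl]butyl]-5-(tert-butyldimethylsilyloxy)-7-methoxy-2-[4-(pivaloyloxy)phenyl]-3,4-dihydro-2H-chromen-8-yl]-3-oxoprop-1-en-1-yl]phenyl pivalate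
Product: 21 (E)-1-[(2R,4S)-5-hydroxy-4-[(2R)-2-hydroxy-4-(4-hydroxyphenyl)butyl]-2-(4-hydroxyphenyl)-7-methoxy-3,4-dihydro-2H-chromen-8-yl]-3-(4-hydroxyphenyl)prop-2-en-1-one (CNP0102599.2)
Conditions: K2CO3, MeOH–THF (3:1), rt; aq. NH4Cl to pH 6
Reagents that add atoms: none
Why: Base-catalysed methanolysis (transesterification) cleaves the three aryl pivalates, the acetate and the aryl silyl ether in one operation, while the early-formed 5-phenoxide (para to the ketone) makes the ring oxygen a poor leaving group and so protects C2 from epimerization.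

**Compound list**

1 | 1-(2,4,6-trihydroxyphenyl)ethan-1-one | CC(=O)c1c(O)cc(O)cc1O | starting material
2 | 1-[4-(tert-butyldimethylsilyloxy)-2,6-dihydroxyphenyl]ethan-1-one | CC(=O)c1c(O)cc(O[Si](C)(C)C(C)(C)C)cc1O | intermediate
3 | 1-[4-(tert-butyldimethylsilyloxy)-2-hydroxy-6-methoxyphenyl]ethan-1-one | CC(=O)c1c(O)cc(O[Si](C)(C)C(C)(C)C)cc1OC | intermediate
4 | 4-hydroxybenzaldehyde | O=Cc1ccc(O)cc1 | starting material
5 | 4-formylphenyl pivalate | CC(C)(C)C(=O)Oc1ccc(C=O)cc1 | intermediate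
6 | 4-[(1S)-1-hydroxybut-3-en-1-yl]phenyl pivalate | C=CC[C@H](O)c1ccc(OC(=O)C(C)(C)C)cc1 | intermediate
7 | 4-[(1R)-1-[2-acetyl-5-(tert-butyldimethylsilyloxy)-3-methoxyphenoxy]but-3-en-1-yl]phenyl pivalate | CC(=O)c1c(OC)cc(O[Si](C)(C)C(C)(C)C)cc1O[C@@H](c1ccc(OC(=O)C(C)(C)C)cc1)CC=C | intermediate
8 | (E)-4-(4-hydroxyphenyl)but-3-en-2-one | CC(=O)/C=C/c1ccc(O)cc1 | starting material
9 | 4-[(E)-3-oxobut-1-en-1-yl]phenyl pivalate | CC(=O)/C=C/c1ccc(OC(=O)C(C)(C)C)cc1 | intermediate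
10 | 4-[(E)-5-(dimethylamino)-3-oxopent-1-en-1-yl]phenyl pivalate | CN(C)CCC(=O)/C=C/c1ccc(OC(=O)C(C)(C)C)cc1 | intermediate
11 | trimethyl[(E)-3-oxo-5-[4-(pivaloyloxy)phenyl]pent-4-en-1-yl]ammonium iodide (not isolated) | C[N+](C)(C)CCC(=O)/C=C/c1ccc(OC(=O)C(C)(C)C)cc1.[I-] | intermediate
12 | 4-[(E)-3-oxopenta-1,4-dien-1-yl]phenyl pivalate | C=CC(=O)/C=C/c1ccc(OC(=O)C(C)(C)C)cc1 | intermediate
13 | 4-[(1R,3E,6E)-1-[2-acetyl-5-(tert-butyldimethylsilyloxy)-3-methoxyphenoxy]-5-oxo-7-[4-(pivaloyloxy)phenyl]hepta-3,6-dien-1-yl]phenyl pivalate | CC(=O)c1c(OC)cc(O[Si](C)(C)C(C)(C)C)cc1O[C@@H](c1ccc(OC(=O)C(C)(C)C)cc1)C/C=C/C(=O)/C=C/c1ccc(OC(=O)C(C)(C)C)cc1 | intermediate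
14 | 4-[(2R,4R)-8-acetyl-5-(tert-butyldimethylsilyloxy)-7-methoxy-4-[(E)-2-oxo-4-[4-(pivaloyloxy)phenyl]but-3-en-1-yl]-3,4-dihydro-2H-chromen-2-yl]phenyl pivalate (2,4-trans) | COc1cc(O[Si](C)(C)C(C)(C)C)c2c(c1C(C)=O)O[C@@H](c1ccc(OC(=O)C(C)(C)C)cc1)C[C@@H]2CC(=O)/C=C/c1ccc(OC(=O)C(C)(C)C)cc1 | intermediate
15 | 4-[(2R,4S)-8-acetyl-5-(tert-butyldimethylsilyloxy)-4-[(2S,3E)-2-hydroxy-4-[4-(pivaloyloxy)phenyl]but-3-en-1-yl]-7-methoxy-3,4-dihydro-2H-chromen-2-yl]phenyl pivalate | COc1cc(O[Si](C)(C)C(C)(C)C)c2c(c1C(C)=O)O[C@@H](c1ccc(OC(=O)C(C)(C)C)cc1)C[C@@H]2C[C@H](O)/C=C/c1ccc(OC(=O)C(C)(C)C)cc1 | intermediate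
16 | 4-[(2R,4S)-8-acetyl-5-(tert-butyldimethylsilyloxy)-4-[(2R)-2-hydroxy-4-[4-(pivaloyloxy)phenyl]butyl]-7-methoxy-3,4-dihydro-2H-chromen-2-yl]phenyl pivalate (not isolated) | COc1cc(O[Si](C)(C)C(C)(C)C)c2c(c1C(C)=O)O[C@@H](c1ccc(OC(=O)C(C)(C)C)cc1)C[C@@H]2C[C@H](O)CCc1ccc(OC(=O)C(C)(C)C)cc1 | intermediate
17 | 4-[(2R,4S)-4-[(2R)-2-acetoxy-4-[4-(pivaloyloxy)phenyl]butyl]-8-acetyl-5-(tert-butyldimethylsilyloxy)-7-methoxy-3,4-dihydro-2H-chromen-2-yl]phenyl pivalate | COc1cc(O[Si](C)(C)C(C)(C)C)c2c(c1C(C)=O)O[C@@H](c1ccc(OC(=O)C(C)(C)C)cc1)C[C@@H]2C[C@H](OC(C)=O)CCc1ccc(OC(=O)C(C)(C)C)cc1 | intermediate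
18 | lithium aldolate of 17 with 5 (β-lithiooxy ketone, both epimers at the new carbinol; not isolated) | COc1cc(O[Si](C)(C)C(C)(C)C)c2c(c1C(=O)CC(O[Li])c1ccc(OC(=O)C(C)(C)C)cc1)O[C@@H](c1ccc(OC(=O)C(C)(C)C)cc1)C[C@@H]2C[C@H](OC(C)=O)CCc1ccc(OC(=O)C(C)(C)C)cc1 | intermediate
19 | β-mesyloxy ketone from 18 (both epimers; not isolated) | COc1cc(O[Si](C)(C)C(C)(C)C)c2c(c1C(=O)CC(OS(C)(=O)=O)c1ccc(OC(=O)C(C)(C)C)cc1)O[C@@H](c1ccc(OC(=O)C(C)(C)C)cc1)C[C@@H]2C[C@H](OC(C)=O)CCc1ccc(OC(=O)C(C)(C)C)cc1 | intermediate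
20 | 4-[(E)-3-[(2R,4S)-4-[(2R)-2-acetoxy-4-[4-(pivaloyloxy)phenyl]butyl]-5-(tert-butyldimethylsilyloxy)-7-methoxy-2-[4-(pivaloyloxy)phenyl]-3,4-dihydro-2H-chromen-8-yl]-3-oxoprop-1-en-1-yl]phenyl pivalate | COc1cc(O[Si](C)(C)C(C)(C)C)c2c(c1C(=O)/C=C/c1ccc(OC(=O)C(C)(C)C)cc1)O[C@@H](c1ccc(OC(=O)C(C)(C)C)cc1)C[C@@H]2C[C@H](OC(C)=O)CCc1ccc(OC(=O)C(C)(C)C)cc1 | intermediate
21 | (E)-1-[(2R,4S)-5-hydroxy-4-[(2R)-2-hydroxy-4-(4-hydroxyphenyl)butyl]-2-(4-hydroxyphenyl)-7-methoxy-3,4-dihydro-2H-chromen-8-yl]-3-(4-hydroxyphenyl)prop-2-en-1-one | COc1cc(O)c2c(c1C(=O)/C=C/c1ccc(O)cc1)O[C@@H](c1ccc(O)cc1)C[C@@H]2C[C@H](O)CCc1ccc(O)cc1 | target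

**Step count and risks**

Total step count: 14. Longest linear sequence: 9 steps (1 → 2 → 5 → 9 → 10 → 11 → 12 → 13 → 14; the branches through steps 3–4 and 6–8 are equally long).

Most likely to fail:

Step 10 (ring closure). The silyloxy-flanked ring carbon may be sluggish, and the 2,4-trans preference rests on the peri-strain argument, so the 2,4-cis isomer may form in part or predominate; it would have to be separated here, because later C2 equilibration of a cis compound would lead into the wrong enantiomeric series. The fallback sets out from 13 and comes back at 14, and changes the nucleophile and the source of stereocontrol. The aryl silyl ether of 13 is removed selectively (Bu4NF–AcOH, THF, 0 °C) to give the free phenol 4-[(1R,3E,6E)-1-(2-acetyl-5-hydroxy-3-methoxyphenoxy)-5-oxo-7-[4-(pivaloyloxy)phenyl]hepta-3,6-dien-1-yl]phenyl pivalate F3. This is cyclized as a phenol ortho-C-alkylation (intramolecular Michael) with a quinine- or quinidine-derived bifunctional squaramide, which binds the enone by hydrogen bonds and the phenol through its amine; the much more nucleophilic phenol reacts under mild conditions, and the pseudo-enantiomeric catalyst that reinforces the trans isomer is chosen, giving the 5-hydroxy chroman F4. Silylation (TBSCl, imidazole, DMF) returns 14.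

Step 5 (Mitsunobu). The phenol is hindered and hydrogen-bonded, and the secondary benzylic alcohol can eliminate to the aryl diene or lose ee. The fallback sets out from 3 and 5 and comes back at 7; it forms the aryl–oxygen bond instead of the alkyl–oxygen bond, so the stereocentre is never touched. Phenol 3 is converted (Tf2O, pyridine, CH2Cl2) into 2-acetyl-5-(tert-butyldimethylsilyloxy)-3-methoxyphenyl trifluoromethanesulfonate F1. Aldehyde 5 is allylated with the enantiomeric reagent (+)-Ipc2B(allyl) to give 4-[(1R)-1-hydroxybut-3-en-1-yl]phenyl pivalate F2. Cross-coupling of the two (Pd2(dba)3 as the zerovalent palladium source, RockPhos, K3PO4, toluene, 80 °C) gives 7 with retention at carbon.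

Step 14 (global deprotection). Pivalate methanolysis may be slow enough for the basic medium to damage the chalcone or open the C2 benzylic ether through the para-phenoxide. The fallback sets out from 17 and comes back at 21; it moves the base-requiring deacylation in front of the chalcone and ends with fluoride. Compound 17 is methanolysed (K2CO3, MeOH) to the tetraol 1-[(2R,4S)-5-hydroxy-4-[(2R)-2-hydroxy-4-(4-hydroxyphenyl)butyl]-2-(4-hydroxyphenyl)-7-methoxy-3,4-dihydro-2H-chromen-8-yl]ethan-1-one F5, which is persilylated (TBSCl, imidazole, DMF, 40 °C) to its tetrakis(tert-butyldimethylsilyl) ether F6. Enolization as in step 13 and addition of commercial 4-(tert-butyldimethylsilyloxy)benzaldehyde give the lithium aldolate F7; mesylation gives the β-mesyloxy ketone F8, and DBU gives the pentakis(tert-butyldimethylsilyl) chalcone F9. HF·pyridine buffered with pyridine (THF, 0 °C → rt) then removes all five silyl groups to give 21.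

**Further compounds**

F1 | step 5 | 2-acetyl-5-(tert-butyldimethylsilyloxy)-3-methoxyphenyl trifluoromethanesulfonate | CC(=O)c1c(OC)cc(O[Si](C)(C)C(C)(C)C)cc1OS(=O)(=O)C(F)(F)F
F2 | step 5 | 4-[(1R)-1-hydroxybut-3-en-1-yl]phenyl pivalate | C=CC[C@@H](O)c1ccc(OC(=O)C(C)(C)C)cc1
F3 | step 10 | 4-[(1R,3E,6E)-1-(2-acetyl-5-hydroxy-3-methoxyphenoxy)-5-oxo-7-[4-(pivaloyloxy)phenyl]hepta-3,6-dien-1-yl]phenyl pivalate | CC(=O)c1c(OC)cc(O)cc1O[C@@H](c1ccc(OC(=O)C(C)(C)C)cc1)C/C=C/C(=O)/C=C/c1ccc(OC(=O)C(C)(C)C)cc1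
F4 | step 10 | 4-[(2R,4R)-8-acetyl-5-hydroxy-7-methoxy-4-[(E)-2-oxo-4-[4-(pivaloyloxy)phenyl]but-3-en-1-yl]-3,4-dihydro-2H-chromen-2-yl]phenyl pivalate (2,4-trans) | COc1cc(O)c2c(c1C(C)=O)O[C@@H](c1ccc(OC(=O)C(C)(C)C)cc1)C[C@@H]2CC(=O)/C=C/c1ccc(OC(=O)C(C)(C)C)cc1
F5 | step 14 | 1-[(2R,4S)-5-hydroxy-4-[(2R)-2-hydroxy-4-(4-hydroxyphenyl)butyl]-2-(4-hydroxyphenyl)-7-methoxy-3,4-dihydro-2H-chromen-8-yl]ethan-1-one | COc1cc(O)c2c(c1C(C)=O)O[C@@H](c1ccc(O)cc1)C[C@@H]2C[C@H](O)CCc1ccc(O)cc1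
F6 | step 14 | tetrakis(tert-butyldimethylsilyl) ether of F5 | COc1cc(O[Si](C)(C)C(C)(C)C)c2c(c1C(C)=O)O[C@@H](c1ccc(O[Si](C)(C)C(C)(C)C)cc1)C[C@@H]2C[C@H](O[Si](C)(C)C(C)(C)C)CCc1ccc(O[Si](C)(C)C(C)(C)C)cc1
F7 | step 14 | lithium aldolate of F6 with 4-(tert-butyldimethylsilyloxy)benzaldehyde (both epimers at the new carbinol) | COc1cc(O[Si](C)(C)C(C)(C)C)c2c(c1C(=O)CC(O[Li])c1ccc(O[Si](C)(C)C(C)(C)C)cc1)O[C@@H](c1ccc(O[Si](C)(C)C(C)(C)C)cc1)C[C@@H]2C[C@H](O[Si](C)(C)C(C)(C)C)CCc1ccc(O[Si](C)(C)C(C)(C)C)cc1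
F8 | step 14 | β-mesyloxy ketone from F7 (both epimers) | COc1cc(O[Si](C)(C)C(C)(C)C)c2c(c1C(=O)CC(OS(C)(=O)=O)c1ccc(O[Si](C)(C)C(C)(C)C)cc1)O[C@@H](c1ccc(O[Si](C)(C)C(C)(C)C)cc1)C[C@@H]2C[C@H](O[Si](C)(C)C(C)(C)C)CCc1ccc(O[Si](C)(C)C(C)(C)C)cc1
F9 | step 14 | pentakis(tert-butyldimethylsilyl) ether of 21 | COc1cc(O[Si](C)(C)C(C)(C)C)c2c(c1C(=O)/C=C/c1ccc(O[Si](C)(C)C(C)(C)C)cc1)O[C@@H](c1ccc(O[Si](C)(C)C(C)(C)C)cc1)C[C@@H]2C[C@H](O[Si](C)(C)C(C)(C)C)CCc1ccc(O[Si](C)(C)C(C)(C)C)cc1
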